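**Plan**
1. Retrosynthetic cuts, in order: C5=C6 (Wittig on a lactol); C10–C11 (the cyclopentanone opens to a cis-γ-lactone carrying CH2Br on C9 and a nitrile-bearing arm on C8); C12–C13 (Michael addition to oct-1-en-3-one) and C8–C12 (tethered Michael addition); last the cyanoacetate ester on the C10 oxygen of a butenolide.
2. Forward order: butenolide (ring O9–C6–C7–C8–C9) from (S)-glyceraldehyde acetonide; temporary δ-lactone through the cyanoacetate tether; tether cut with loss of CO2, leaving C10–Br and the C11 nitrile; cyclopentanone closed at C10–C11; α-chain by Wittig; ketals off.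
3. Stereochemistry: C9 is bought; C8 is relayed from C9, because the tethered carbanion can reach C8 only on the face that carries C10; C12 is set by equilibration on the cis-fused bicycle in the key step; the 5Z-alkene comes from the unstabilised ylide.
4. Enabling feature: O9 and C7 are cis across C8–C9, so O9 and C6 can be tied into a γ-lactone; C10 and the C12 arm are then cis on that ring, and a radical at C10 reaches the nitrile carbon C11 (C10–C9–C8–C12–C11) to give the cis-fused 2-oxabicyclo[3.3.0]octane with C11 at the ketone level.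

Key step: step 6

Remark: positions are given in prostanoic acid numbering (C1 = carboxyl carbon, C20 = chain end); C12 is carried as both epimers from step 4 and is fixed in step 6.

**Step 1**
Reactants: 1 (S)-glyceraldehyde acetonide; 2 methyl (triphenylphosphoranylidene)acetate
Product: 3 methyl (2Z)-3-[(4R)-2,2-dimethyl-1,3-dioxolan-4-yl]prop-2-enoate
Conditions: MeOH, 0 °C to rt; chromatography
Reagents that add atoms: none
Why: Wittig olefination with a stabilised ylide, which with α-alkoxy aldehydes in methanol should give mainly the Z-enoate; C9 comes unchanged from 1.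

**Step 2**
Reactants: 3 Z-enoate
Product: 4 (5R)-5-(hydroxymethyl)furan-2(5H)-one
Conditions: H2SO4 (cat.), MeOH–H2O, rt
Reagents that add atoms: none
Why: Acid-catalysed acetonide cleavage followed by lactonisation of the Z-γ-hydroxy enoate (only the Z-isomer can close) should give the butenolide with C9 untouched.

**Step 3**
Reactants: 4 butenolide alcohol; 5 cyanoacetic acid
Product: 6 [(2R)-5-oxo-2,5-dihydrofuran-2-yl]methyl cyanoacetate
Conditions: DCC, CH2Cl2, 0 °C to rt
Reagents that add atoms: none
Why: Carbodiimide esterification of the primary alcohol, run without amine base so that the butenolide is not enolised.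

**Step 4**
Reactants: 6 cyanoacetate ester; 7 oct-1-en-3-one
Product: 9 (3aR,7aR)-2,5-dioxo-4-(3-oxooctyl)hexahydro-4H-furo[2,3-c]pyran-4-carbonitrile, via cis-fused cyano bis-lactone 8 (not isolated)
Conditions: Cs2CO3 (0.2 equiv), MeCN, 0 °C, high dilution; then 7, rt
Reagents that add atoms: none
Why: Base-catalysed intramolecular Michael addition (6-exo-trig) of the cyanoacetate carbanion, delivered through the ester tether on the face of C10, should set C8 with the new C8–C12 bond cis to C9–C10, and the still acidic C12–H then adds to the vinyl ketone in a second Michael addition that installs C13–C20; substoichiometric carbonate should deprotonate only the cyanoacetate C–H and not the butenolide γ-position.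

**Step 5**
Reactants: 9 quaternary cyano bis-lactone
Product: 11 2-[(2R,3R)-2-(bromomethyl)-5-oxooxolan-3-yl]-5-oxodecanenitrile, via bromo cyano acid 10 (not isolated)
Conditions: pyridinium bromide, dry DMF, 120 °C
Reagents that add atoms: pyridinium bromide, [Br-].c1cc[nH+]cc1
Why: Halide-induced decarboxylative ring opening of an α-cyano lactone (Krapcho-type dealkoxycarbonylation, as in the conversion of α-acyl lactones into ω-halo ketones): bromide should attack the primary C10 by SN2, the α-cyano carboxylate loses CO2 and the nitrile anion is protonated by pyridinium, so the tether leaves while C10–Br and the C11 nitrile stay; C8 and C9 are not touched.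

**Step 6**
Reactants: 11 bromo nitrile lactone
Product: 13 (3aR,4R,6aS)-4-(3-oxooctyl)hexahydro-2H-cyclopenta[b]furan-2,5(3H)-dione, via N-H ketimine 12 (not isolated)
Conditions: Bu3SnH, AIBN (cat.), PhH (5 mM), 80 °C, syringe-pump addition; then AcOH–H2O–THF, rt
Reagents that add atoms: water, O
Why: Bu3Sn• abstracts bromine from C10, the primary radical adds to the nitrile carbon C11, the iminyl radical takes hydrogen from Bu3SnH, and the ketimine 12 is hydrolysed to the ketone on mild acidic work-up. The closest known reaction type is the tin hydride-mediated cyclisation of ω-haloalkyl nitriles to cyclopentanones, as used on furanoside and pyranoside templates. The new ring (C8–C9–C10–C11–C12) closes 5-exo-dig and can only be cis-fused to the γ-lactone, because C10 and the C12 arm are cis on that ring, so C8 and C9 pass through unchanged. C12, the one centre still open, should be settled after closure by ketimine–enamine and then keto–enol equilibration under the mild acid, which should place the 3-oxooctyl chain on the convex face, trans to the lactone CH2 on C8. The step needs cyclisation to beat direct reduction of the C10 radical and fragmentation of the iminyl radical (cyano transfer); slow addition at high dilution keeps the hydride concentration low, and the iminyl radical should be the thermodynamic sink of the reversible manifold. Base-free conditions keep the β-acyloxy ketone from eliminating.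

**Step 7**
Reactants: 13 diketo lactone
Product: 14 (3aR,4R,6aS)-4-[2-(2-pentyl-1,3-dioxolan-2-yl)ethyl]tetrahydro-3H-spiro[cyclopenta[b]furan-5,2'-[1,3]dioxolan]-2-one
Conditions: TMSOCH2CH2OTMS, TMSOTf (cat.), CH2Cl2, −78 to −20 °C
Reagents that add atoms: 1,2-bis(trimethylsilyloxy)ethane, C[Si](C)(C)OCCO[Si](C)(C)C
Why: Noyori ketalisation is aprotic and runs at low temperature, so both ketones should be masked without enolisation at C12 or loss of the β-acyloxy group.

**Step 8**
Reactants: 14 bis-ketal lactone
Product: 15 the corresponding lactol (2-hydroxy compound, both anomers)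
Conditions: i-Bu2AlH, CH2Cl2, −78 °C; Rochelle salt work-up
Reagents that add atoms: none
Why: Partial reduction of a γ-lactone to the lactol by i-Bu2AlH at low temperature; the ketals are inert.

**Step 9**
Reactants: 15 lactol; 16 (4-carboxybutyl)triphenylphosphonium bromide
Product: 17 (5Z)-9α-hydroxy-11,11:15,15-bis(ethylenedioxy)prost-5-enoic acid
Conditions: 16, KOt-Bu, THF, 0 °C; then 15, rt; aq. citric acid to pH 5
Reagents that add atoms: none
Why: Wittig olefination of the lactol (through its open hydroxy aldehyde) with the unstabilised ylide under lithium-free conditions should give the 5Z-alkene and frees the C9 hydroxyl.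

**Step 10**
Reactants: 17 bis-ketal hydroxy acid
Product: 18 13,14-dihydro-15-keto-PGD2
Conditions: AcOH–H2O–THF (3:1:1), 40 °C
Reagents that add atoms: water, O
Why: Acid-catalysed ketal hydrolysis under the mild aqueous acetic acid conditions that D-type β-ketols are known to tolerate should release both ketones without dehydration.

**Compound list**
1 | (S)-2,2-dimethyl-1,3-dioxolane-4-carbaldehyde ((S)-glyceraldehyde acetonide) | CC1(C)OC[C@H](O1)C=O | starting material
2 | methyl (triphenylphosphoranylidene)acetate | COC(=O)C=P(c1ccccc1)(c1ccccc1)c1ccccc1 | starting material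
3 | methyl (2Z)-3-[(4R)-2,2-dimethyl-1,3-dioxolan-4-yl]prop-2-enoate | CC1(C)OC[C@H](O1)/C=C\C(=O)OC | intermediate
4 | (5R)-5-(hydroxymethyl)furan-2(5H)-one | OC[C@@H]1OC(=O)C=C1 | intermediate
5 | cyanoacetic acid | N#CCC(=O)O | starting material
6 | [(2R)-5-oxo-2,5-dihydrofuran-2-yl]methyl cyanoacetate | N#CCC(=O)OC[C@@H]1OC(=O)C=C1 | intermediate
7 | oct-1-en-3-one | C=CC(=O)CCCCC | starting material
8 | (3aR,7aR)-2,5-dioxohexahydro-4H-furo[2,3-c]pyran-4-carbonitrile (cis-fused γ-lactone/δ-lactone, both C4 epimers) | O=C1C[C@H]2[C@@H](O1)COC(=O)C2C#N | intermediate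
9 | (3aR,7aR)-2,5-dioxo-4-(3-oxooctyl)hexahydro-4H-furo[2,3-c]pyran-4-carbonitrile | O=C1C[C@H]2[C@@H](O1)COC(=O)C2(C#N)CCC(=O)CCCCC | intermediate
10 | 2-[(2R,3R)-2-(bromomethyl)-5-oxooxolan-3-yl]-2-cyano-5-oxodecanoic acid (present as its pyridinium salt) | O=C1C[C@H](C(C#N)(CCC(=O)CCCCC)C(=O)O)[C@H](CBr)O1 | intermediate
11 | 2-[(2R,3R)-2-(bromomethyl)-5-oxooxolan-3-yl]-5-oxodecanenitrile (cis-lactone, both epimers at the nitrile-bearing carbon) | O=C1C[C@H](C(C#N)CCC(=O)CCCCC)[C@H](CBr)O1 | intermediate
12 | (3aR,6aS)-5-imino-4-(3-oxooctyl)hexahydro-2H-cyclopenta[b]furan-2-one (both C4 epimers) | O=C1C[C@H]2[C@@H](O1)CC(=N)C2CCC(=O)CCCCC | intermediate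
13 | (3aR,4R,6aS)-4-(3-oxooctyl)hexahydro-2H-cyclopenta[b]furan-2,5(3H)-dione | O=C1C[C@H]2[C@@H](O1)CC(=O)[C@@H]2CCC(=O)CCCCC | intermediate
14 | (3aR,4R,6aS)-4-[2-(2-pentyl-1,3-dioxolan-2-yl)ethyl]tetrahydro-3H-spiro[cyclopenta[b]furan-5,2'-[1,3]dioxolan]-2-one | O=C1C[C@H]2[C@@H](O1)CC3(OCCO3)[C@@H]2CCC4(CCCCC)OCCO4 | intermediate
15 | lactol of 14 (2-hydroxy compound, both anomers) | OC1C[C@H]2[C@@H](O1)CC3(OCCO3)[C@@H]2CCC4(CCCCC)OCCO4 | intermediate
16 | (4-carboxybutyl)triphenylphosphonium bromide | [Br-].OC(=O)CCCC[P+](c1ccccc1)(c1ccccc1)c1ccccc1 | starting material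
17 | (5Z)-9α-hydroxy-11,11:15,15-bis(ethylenedioxy)prost-5-enoic acid | CCCCCC1(OCCO1)CC[C@H]2C3(OCCO3)C[C@H](O)[C@@H]2C/C=C\CCCC(=O)O | intermediate
18 | 13,14-dihydro-15-keto-PGD2, (5Z)-7-[(1R,2R,5S)-5-hydroxy-3-oxo-2-(3-oxooctyl)cyclopentyl]hept-5-enoic acid | CCCCCC(=O)CC[C@H]1C(=O)C[C@H](O)[C@@H]1C/C=C\CCCC(=O)O | target

Total step count: 10. Longest linear sequence: 10 steps (1 to 18).

**Steps most likely to fail**

Step 5. Adventitious water or pyridine may attack the activated lactone at the acyl carbon instead of bromide attacking C10, and the primary bromide may re-close or lose HBr at 120 °C before CO2 has left. The fallback sets out from 9 and returns at 11; it cleaves the tether at the acyl carbon on purpose and introduces the halide separately. LiOH in THF–H2O at 0 °C, then acidification (the γ-lactone re-closes), should give 2-cyano-2-[(2R,3R)-2-(hydroxymethyl)-5-oxooxolan-3-yl]-5-oxodecanoic acid F1. Warming F1 in DMF at about 110 °C should decarboxylate it to 2-[(2R,3R)-2-(hydroxymethyl)-5-oxooxolan-3-yl]-5-oxodecanenitrile F2. An Appel reaction (PPh3, CBr4, CH2Cl2, 0 °C) then gives 11.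

Step 6. Hydrogen transfer may reach the C10 radical before it has added to the weakly radicophilic nitrile, or the iminyl radical may fragment towards C12 and move the cyano group to C10. The fallback sets out from 4 and returns at 13; it replaces the nitrile by an S-phenyl thioester, an acyl-transfer radical acceptor whose adduct collapses to the ketone by loss of PhS•, so no iminyl radical is involved.
- Alcohol 4 is esterified (DCC, CH2Cl2) with 3-oxo-3-(phenylsulfanyl)propanoic acid to [(2R)-5-oxo-2,5-dihydrofuran-2-yl]methyl 3-oxo-3-(phenylsulfanyl)propanoate F3.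
- Cs2CO3 (cat.) and then 7, as in step 4, should give, through S-phenyl (3aR,7aR)-2,5-dioxohexahydro-4H-furo[2,3-c]pyran-4-carbothioate F4, the quaternary S-phenyl (3aR,7aR)-2,5-dioxo-4-(3-oxooctyl)hexahydro-4H-furo[2,3-c]pyran-4-carbothioate F5.
- Pyridinium bromide in DMF, as in step 5, should give, through 2-[(2R,3R)-2-(bromomethyl)-5-oxooxolan-3-yl]-5-oxo-2-[(phenylsulfanyl)carbonyl]decanoic acid F6, S-phenyl 2-[(2R,3R)-2-(bromomethyl)-5-oxooxolan-3-yl]-5-oxodecanethioate F7.
- With Bu3SnH/AIBN in PhH at 80 °C the C10 radical should add to the thioester carbonyl (5-exo-trig) and the alkoxy radical expel PhS•, giving 13 directly.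

Step 10. Acid-promoted dehydration of the β-ketol towards the cyclopentenone may compete with the slower hydrolysis of the cyclopentanone ketal. The fallback sets out from 13 and returns at 18; it masks the ketones as thioketals, which are removed oxidatively near neutral pH. Propane-1,3-dithiol with BF3·OEt2 (CH2Cl2, 0 °C) should convert 13 into the 11,15-bis(1,3-dithiane) lactone F8. i-Bu2AlH at −78 °C gives the bis(1,3-dithiane) lactol F9. Wittig reaction with 16/KOt-Bu gives (5Z)-9α-hydroxyprost-5-enoic acid 11,15-bis(propane-1,3-diyl dithioketal) F10. PhI(OCOCF3)2 in aqueous MeCN buffered with NaHCO3 at 0 °C then releases both ketones to give 18.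

**Further compounds**
F1 | step 5 | 2-cyano-2-[(2R,3R)-2-(hydroxymethyl)-5-oxooxolan-3-yl]-5-oxodecanoic acid | O=C1C[C@H](C(C#N)(CCC(=O)CCCCC)C(=O)O)[C@H](CO)O1
F2 | step 5 | 2-[(2R,3R)-2-(hydroxymethyl)-5-oxooxolan-3-yl]-5-oxodecanenitrile | O=C1C[C@H](C(C#N)CCC(=O)CCCCC)[C@H](CO)O1
F3 | step 6 | [(2R)-5-oxo-2,5-dihydrofuran-2-yl]methyl 3-oxo-3-(phenylsulfanyl)propanoate | O=C(CC(=O)Sc1ccccc1)OC[C@@H]1OC(=O)C=C1
F4 | step 6 | S-phenyl (3aR,7aR)-2,5-dioxohexahydro-4H-furo[2,3-c]pyran-4-carbothioate | O=C1C[C@H]2[C@@H](O1)COC(=O)C2C(=O)Sc1ccccc1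
F5 | step 6 | S-phenyl (3aR,7aR)-2,5-dioxo-4-(3-oxooctyl)hexahydro-4H-furo[2,3-c]pyran-4-carbothioate | O=C1C[C@H]2[C@@H](O1)COC(=O)C2(CCC(=O)CCCCC)C(=O)Sc1ccccc1
F6 | step 6 | 2-[(2R,3R)-2-(bromomethyl)-5-oxooxolan-3-yl]-5-oxo-2-[(phenylsulfanyl)carbonyl]decanoic acid | O=C1C[C@H](C(CCC(=O)CCCCC)(C(=O)O)C(=O)Sc2ccccc2)[C@H](CBr)O1
F7 | step 6 | S-phenyl 2-[(2R,3R)-2-(bromomethyl)-5-oxooxolan-3-yl]-5-oxodecanethioate | O=C1C[C@H](C(CCC(=O)CCCCC)C(=O)Sc2ccccc2)[C@H](CBr)O1
F8 | step 10 | 11,15-bis(1,3-dithiane) analogue of lactone 14 | O=C1C[C@H]2[C@@H](O1)CC3(SCCCS3)[C@@H]2CCC4(CCCCC)SCCCS4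
F9 | step 10 | 11,15-bis(1,3-dithiane) analogue of lactol 15 | OC1C[C@H]2[C@@H](O1)CC3(SCCCS3)[C@@H]2CCC4(CCCCC)SCCCS4
F10 | step 10 | (5Z)-9α-hydroxyprost-5-enoic acid 11,15-bis(propane-1,3-diyl dithioketal) | CCCCCC1(SCCCS1)CC[C@H]2C3(SCCCS3)C[C@H](O)[C@@H]2C/C=C\CCCC(=O)O
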